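**Strategy**

Numbering: tetralin C1 carries the side chain C11–C16, C4 the methyl, C5 the hydroxyl, C8 the carboxyl; ring A is the arene, ring B the saturated ring. The plan hinges on the C11–C12 bond. C11, the exocyclic methine on C1 of ring B, holds a methyl group and the C12–C13 unit, so it can come from the inner carbon of a vinyl group on a dihydronaphthalene that gains hydrogen at its terminus and a vinyl group from ethylene. One nickel-catalysed asymmetric hydrovinylation thus makes C11–C12, the C11 methyl and the C11 configuration, leaving an alkene handle. The precursor is diene 11: C1 vinyl, C5 methoxy, C8 methyl ester, C4 centre set.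

Key step: step 9

Assumption: the sense of induction of the phosphoramidite ligand L1 (steps 1 and 9) and of the phosphino-oxazoline ligand (step 12) is taken from simpler substrates of the same classes; both antipodes of each ligand are available, and "L1" or "tBu-PHOX" means the antipode that delivers the configuration drawn, to be fixed on a small scale.

Ligands: L1 = O,O′-(1,1′-binaphthalene-2,2′-diyl) N,N-bis(1-phenylethyl)phosphoramidite; tBu-PHOX = 4-tert-butyl-2-[2-(diphenylphosphino)phenyl]-4,5-dihydrooxazole.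

Design note: the phenol and the acid are unmasked before the isomerisable 4-methylpent-3-enoate is attached and are carried through the acylation as allyl groups, so that the last step is a neutral deprotection.

**Route**

Step 1
Reactants: 1 2-methoxystyrene; 2 ethylene
Product: 3 1-[(2R)-but-3-en-2-yl]-2-methoxybenzene
Conditions: [(allyl)NiBr]2 (0.7 mol%), L1 (1.5 mol%), Na[B(3,5-(CF3)2C6H3)4] (2 mol%), ethylene (1 atm), CH2Cl2, −70 °C
Reagents that add atoms: none
Why: Nickel-catalysed asymmetric hydrovinylation of a vinylarene, in which a cationic nickel hydride adds to the styrene, ethylene inserts at the benzylic carbon and β-hydride elimination should release the branched 3-arylbut-1-ene, the phosphoramidite on nickel choosing the alkene face so that the benzylic centre (the later C4) is (R).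

Step 2
Reactants: 3 1-[(2R)-but-3-en-2-yl]-2-methoxybenzene
Product: 4 (4R)-4-(2-methoxyphenyl)pentanal
Conditions: Rh(acac)(CO)2 (0.5 mol%), Xantphos (2 mol%), CO/H2 (1:1, 20 bar), toluene, 80 °C
Reagents that add atoms: carbon monoxide, [C-]#[O+]
Why: Rhodium-catalysed hydroformylation with a wide-bite-angle diphosphine should place the formyl group on the terminal carbon (the allylic branch reinforces linear selectivity), and the low isomerisation tendency of this catalyst should leave the benzylic centre untouched.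

Step 3
Reactants: 4 (4R)-4-(2-methoxyphenyl)pentanal
Product: 5 (4R)-4-(2-methoxyphenyl)pentanoic acid
Conditions: NaClO2, NaH2PO4, 2-methyl-2-butene, t-BuOH/H2O, 0 °C → rt
Reagents that add atoms: sodium chlorite, [Na+].[O-]Cl=O
Why: Pinnick oxidation converts the aldehyde into the acid under buffered conditions, with 2-methyl-2-butene trapping hypochlorous acid so that the anisole ring is not chlorinated and the remote stereocentre is not at risk.

Step 4
Reactants: 5 (4R)-4-(2-methoxyphenyl)pentanoic acid
Product: 6 (4R)-5-methoxy-4-methyl-3,4-dihydronaphthalen-1(2H)-one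
Conditions: P2O5/MeSO3H (1:10 w/w), 40 °C
Reagents that add atoms: none
Why: Intramolecular Friedel–Crafts acylation can close the six-membered ring only at the free ortho position of the arene (the other ortho position carries the methoxy group), as in the standard preparation of 5-methoxy-1-tetralones, and no pathway touches the benzylic C4 centre.

Step 5
Reactants: 6 (4R)-5-methoxy-4-methyl-3,4-dihydronaphthalen-1(2H)-one
Product: 7 (4R)-8-bromo-5-methoxy-4-methyl-3,4-dihydronaphthalen-1(2H)-one
Conditions: N-bromosuccinimide, MeCN, 0 °C → rt, dark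
Reagents that add atoms: N-bromosuccinimide, O=C1CCC(=O)N1Br
Why: Electrophilic aromatic bromination in a polar solvent should go para to the methoxy group (C8), because C6 is shielded by the methoxy methyl group that the peri C4 methyl turns towards it, and ionic conditions avoid bromination next to the ketone or at the benzylic position.

Step 6
Reactants: 7 (4R)-8-bromo-5-methoxy-4-methyl-3,4-dihydronaphthalen-1(2H)-one
Product: 8 methyl (5R)-4-methoxy-5-methyl-8-oxo-5,6,7,8-tetrahydronaphthalene-1-carboxylate
Conditions: Pd(OAc)2 (3 mol%), Xantphos (3 mol%), CO (1 atm), MeOH, Et3N, toluene, 80 °C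
Reagents that add atoms: carbon monoxide, [C-]#[O+]; methanol, CO
Why: Palladium-catalysed alkoxycarbonylation, in which oxidative addition of the aryl bromide (activated by the ortho carbonyl group), CO insertion and methanolysis of the acylpalladium species should give the methyl ester at low CO pressure.

Step 7
Reactants: 8 methyl (5R)-4-methoxy-5-methyl-8-oxo-5,6,7,8-tetrahydronaphthalene-1-carboxylate
Product: 10 methyl (5R)-4-methoxy-5-methyl-8-{[(trifluoromethyl)sulfonyl]oxy}-5,6-dihydronaphthalene-1-carboxylate, via potassium enolate 9 (not isolated)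
Conditions: KN(SiMe3)2, THF, −78 °C; then N-(5-chloropyridin-2-yl)bis(trifluoromethanesulfonimide), −78 °C
Reagents that add atoms: N-(5-chloropyridin-2-yl)bis(trifluoromethanesulfonimide), Clc1ccc(N(S(=O)(=O)C(F)(F)F)S(=O)(=O)C(F)(F)F)nc1
Why: Kinetic enolate formation at C2, the only enolisable position, followed by O-sulfonylation with a triflimide that reacts at −78 °C should give the enol triflate before the enolate oxygen can attack the neighbouring C8 ester, and the C4 centre is not acidic under these conditions.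

Step 8
Reactants: 10 methyl (5R)-4-methoxy-5-methyl-8-{[(trifluoromethyl)sulfonyl]oxy}-5,6-dihydronaphthalene-1-carboxylate
Product: 11 methyl (5R)-8-ethenyl-4-methoxy-5-methyl-5,6-dihydronaphthalene-1-carboxylate
Conditions: vinylboronic acid pinacol ester, PdCl2(dppf) (3 mol%), K3PO4, THF/H2O, 50 °C
Reagents that add atoms: vinylboronic acid pinacol ester, C=CB1OC(C)(C)C(C)(C)O1
Why: Suzuki–Miyaura coupling of the alkenyl triflate with the vinylboronate should give the 1-vinyl-3,4-dihydronaphthalene under mild phosphate conditions that leave the hindered aryl ester intact.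

Step 9
Reactants: 11 methyl (5R)-8-ethenyl-4-methoxy-5-methyl-5,6-dihydronaphthalene-1-carboxylate; 2 ethylene
Product: 12 methyl (5R)-8-[(2S)-but-3-en-2-yl]-4-methoxy-5-methyl-5,6-dihydronaphthalene-1-carboxylate
Conditions: [(allyl)NiBr]2 (2.5 mol%), L1 (5 mol%), Na[B(3,5-(CF3)2C6H3)4] (6 mol%), ethylene (1 atm), CH2Cl2, −70 → −55 °C
Reagents that add atoms: none
Why: Nickel-catalysed asymmetric 1,2-hydrovinylation of a 1,3-diene, the reaction type established for 1-vinylcycloalkenes and vinylarenes: the cationic nickel hydride formed from the allylnickel precursor and ethylene adds to the terminal CH2 of the vinyl group (which becomes the C11 methyl) and gives an allylnickel species spanning C11, C1 and C2. Ethylene inserts at the exocyclic terminus C11, forming C11–C12, and β-hydride elimination should release diene 12 and regenerate the hydride. No ring is closed. The new C11 centre is set by the phosphoramidite on nickel, which selects the face of the allyl terminus at which ethylene inserts (catalyst control, independent of the remote C4 centre), and the (S) configuration is required. The step needs 1,2- over 1,4-addition and no isomerisation of the product alkenes or ethylene oligomerisation: reaction at C11 keeps C1=C2 conjugated with ring A whereas reaction at C2 would not, C11 is the less hindered allyl terminus, and low temperature with the weakly coordinating borate anion suppresses isomerisation. The C8 ester next to the diene is the main uncertainty, since it may bind the cationic nickel centre.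

Step 10
Reactants: 13 (2S)-3-bromo-2-methylpropan-1-ol
Product: 14 [(2S)-3-bromo-2-methylpropoxy](tert-butyl)dimethylsilane
Conditions: t-BuMe2SiCl, imidazole, CH2Cl2, 0 °C → rt
Reagents that add atoms: tert-butyldimethylsilyl chloride, CC(C)(C)[Si](C)(C)Cl
Why: Standard imidazole-mediated silylation of a primary alcohol masks the hydroxyl group for the organometallic step without touching the stereocentre or the bromide.

Step 11
Reactants: 12 methyl (5R)-8-[(2S)-but-3-en-2-yl]-4-methoxy-5-methyl-5,6-dihydronaphthalene-1-carboxylate; 14 [(2S)-3-bromo-2-methylpropoxy](tert-butyl)dimethylsilane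
Product: 16 methyl (5R)-8-[(2S,6R)-7-{[tert-butyl(dimethyl)silyl]oxy}-6-methylheptan-2-yl]-4-methoxy-5-methyl-5,6-dihydronaphthalene-1-carboxylate, via B-alkyl-9-borabicyclononane 15 (not isolated)
Conditions: 9-BBN (1.1 equiv), THF, 0 °C → rt; then 14, Pd(OAc)2 (4 mol%), PCy3 (8 mol%), K3PO4·H2O, THF, rt → 40 °C
Reagents that add atoms: none
Why: Anti-Markovnikov hydroboration with 9-BBN is selective for the monosubstituted alkene over the trisubstituted ring alkene and the ester, and the primary alkylborane should undergo B-alkyl Suzuki–Miyaura coupling with the primary alkyl bromide under Pd(OAc)2/PCy3 catalysis (the bulky electron-rich phosphine promotes oxidative addition and retards β-hydride elimination), forming C13–C14 without creating or disturbing a stereocentre.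

Step 12
Reactants: 16 methyl (5R)-8-[(2S,6R)-7-{[tert-butyl(dimethyl)silyl]oxy}-6-methylheptan-2-yl]-4-methoxy-5-methyl-5,6-dihydronaphthalene-1-carboxylate
Product: 17 methyl (5R,8S)-8-[(2S,6R)-7-{[tert-butyl(dimethyl)silyl]oxy}-6-methylheptan-2-yl]-4-methoxy-5-methyl-5,6,7,8-tetrahydronaphthalene-1-carboxylate
Conditions: [Ir(cod)(tBu-PHOX)][B(3,5-(CF3)2C6H3)4] (2 mol%), H2 (50 bar), CH2Cl2, rt
Reagents that add atoms: none
Why: Iridium-catalysed asymmetric hydrogenation of a trisubstituted aryl alkene with a cationic phosphino-oxazoline complex, the catalyst class established for 1-alkyl-3,4-dihydronaphthalenes, should saturate C1=C2 with the ligand choosing the face (catalyst control over the resident C4 and C11 centres) so that hydrogen enters C1 syn to the C4 methyl, giving the (1S) centre with the side chain trans to that methyl group.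

Step 13
Reactants: 17 methyl (5R,8S)-8-[(2S,6R)-7-{[tert-butyl(dimethyl)silyl]oxy}-6-methylheptan-2-yl]-4-methoxy-5-methyl-5,6,7,8-tetrahydronaphthalene-1-carboxylate
Product: 19 (5R,8S)-4-hydroxy-8-[(2S,6R)-7-hydroxy-6-methylheptan-2-yl]-5-methyl-5,6,7,8-tetrahydronaphthalene-1-carboxylic acid, via disodium phenolate carboxylate 18 (not isolated)
Conditions: NaSEt, DMF, 130 °C; then 2 M HCl, THF/H2O, rt
Reagents that add atoms: none
Why: Thiolate SN2 O-demethylation cleaves both the aryl methyl ether and the hindered methyl ester at their methyl carbons (attack at methyl is insensitive to crowding around the carboxyl group), and the acidic aqueous second stage hydrolyses the primary silyl ether, none of which touches a stereocentre.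

Step 14
Reactants: 19 (5R,8S)-4-hydroxy-8-[(2S,6R)-7-hydroxy-6-methylheptan-2-yl]-5-methyl-5,6,7,8-tetrahydronaphthalene-1-carboxylic acid
Product: 20 prop-2-en-1-yl (5R,8S)-8-[(2S,6R)-7-hydroxy-6-methylheptan-2-yl]-5-methyl-4-(prop-2-en-1-yloxy)-5,6,7,8-tetrahydronaphthalene-1-carboxylate
Conditions: allyl bromide, K2CO3, DMF, rt
Reagents that add atoms: allyl bromide, C=CCBr
Why: Williamson-type O-alkylation under carbonate conditions alkylates only the phenoxide and the carboxylate, since K2CO3 does not deprotonate the aliphatic C16 hydroxyl, so both acidic groups are masked in one operation as groups removable under neutral conditions.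

Step 15
Reactants: 20 prop-2-en-1-yl (5R,8S)-8-[(2S,6R)-7-hydroxy-6-methylheptan-2-yl]-5-methyl-4-(prop-2-en-1-yloxy)-5,6,7,8-tetrahydronaphthalene-1-carboxylate; 21 4-methylpent-3-enoic acid
Product: 22 prop-2-en-1-yl (5R,8S)-5-methyl-8-{(2S,6R)-6-methyl-7-[(4-methylpent-3-enoyl)oxy]heptan-2-yl}-4-(prop-2-en-1-yloxy)-5,6,7,8-tetrahydronaphthalene-1-carboxylate
Conditions: EDC·HCl, DMAP (10 mol%), CH2Cl2, 0 °C → rt
Reagents that add atoms: none
Why: Steglich-type carbodiimide esterification of the only free hydroxyl group (C16–OH) should proceed cleanly, and low temperature with only catalytic DMAP keeps the β,γ-double bond of the acyl group from moving into conjugation.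

Step 16
Reactants: 22 prop-2-en-1-yl (5R,8S)-5-methyl-8-{(2S,6R)-6-methyl-7-[(4-methylpent-3-enoyl)oxy]heptan-2-yl}-4-(prop-2-en-1-yloxy)-5,6,7,8-tetrahydronaphthalene-1-carboxylate
Product: 23 (5R,8S)-4-hydroxy-5-methyl-8-{(2S,6R)-6-methyl-7-[(4-methylpent-3-enoyl)oxy]heptan-2-yl}-5,6,7,8-tetrahydronaphthalene-1-carboxylic acid
Conditions: Pd(PPh3)4 (5 mol%), morpholine, THF, rt
Reagents that add atoms: none
Why: Palladium-catalysed deallylation of Tsuji–Trost type, in which zerovalent palladium ionises the allyl ester and the allyl aryl ether to π-allylpalladium species that morpholine captures, should free the acid and the phenol under near-neutral conditions that affect neither the alkyl ester, its trisubstituted alkene nor any stereocentre.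

**Compound list**

1 | 2-methoxystyrene | COc1ccccc1C=C | starting material
2 | ethylene | C=C | starting material
3 | 1-[(2R)-but-3-en-2-yl]-2-methoxybenzene | C=C[C@@H](C)c1ccccc1OC | intermediate
4 | (4R)-4-(2-methoxyphenyl)pentanal | O=CCC[C@@H](C)c1ccccc1OC | intermediate
5 | (4R)-4-(2-methoxyphenyl)pentanoic acid | OC(=O)CC[C@@H](C)c1ccccc1OC | intermediate
6 | (4R)-5-methoxy-4-methyl-3,4-dihydronaphthalen-1(2H)-one | O=C1CC[C@@H](C)c2c(OC)cccc21 | intermediate
7 | (4R)-8-bromo-5-methoxy-4-methyl-3,4-dihydronaphthalen-1(2H)-one | O=C1CC[C@@H](C)c2c(OC)ccc(Br)c21 | intermediate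
8 | methyl (5R)-4-methoxy-5-methyl-8-oxo-5,6,7,8-tetrahydronaphthalene-1-carboxylate | O=C1CC[C@@H](C)c2c(OC)ccc(C(=O)OC)c21 | intermediate
9 | potassium (4R)-5-methoxy-8-(methoxycarbonyl)-4-methyl-3,4-dihydronaphthalen-1-olate (potassium enolate of 8) | [K+].[O-]C1=CC[C@@H](C)c2c(OC)ccc(C(=O)OC)c21 | intermediate
10 | methyl (5R)-4-methoxy-5-methyl-8-{[(trifluoromethyl)sulfonyl]oxy}-5,6-dihydronaphthalene-1-carboxylate | FC(F)(F)S(=O)(=O)OC1=CC[C@@H](C)c2c(OC)ccc(C(=O)OC)c21 | intermediate
11 | methyl (5R)-8-ethenyl-4-methoxy-5-methyl-5,6-dihydronaphthalene-1-carboxylate | C=CC1=CC[C@@H](C)c2c(OC)ccc(C(=O)OC)c21 | intermediate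
12 | methyl (5R)-8-[(2S)-but-3-en-2-yl]-4-methoxy-5-methyl-5,6-dihydronaphthalene-1-carboxylate | C=C[C@H](C)C1=CC[C@@H](C)c2c(OC)ccc(C(=O)OC)c21 | intermediate
13 | (2S)-3-bromo-2-methylpropan-1-ol | OC[C@H](C)CBr | starting material
14 | [(2S)-3-bromo-2-methylpropoxy](tert-butyl)dimethylsilane | CC(C)(C)[Si](C)(C)OC[C@H](C)CBr | intermediate
15 | methyl (5R)-8-[(2S)-4-(9-borabicyclo[3.3.1]nonan-9-yl)butan-2-yl]-4-methoxy-5-methyl-5,6-dihydronaphthalene-1-carboxylate | C1CCC2CCCC1B2CC[C@H](C)C1=CC[C@@H](C)c2c(OC)ccc(C(=O)OC)c21 | intermediate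
16 | methyl (5R)-8-[(2S,6R)-7-{[tert-butyl(dimethyl)silyl]oxy}-6-methylheptan-2-yl]-4-methoxy-5-methyl-5,6-dihydronaphthalene-1-carboxylate | CC(C)(C)[Si](C)(C)OC[C@H](C)CCC[C@H](C)C1=CC[C@@H](C)c2c(OC)ccc(C(=O)OC)c21 | intermediate
17 | methyl (5R,8S)-8-[(2S,6R)-7-{[tert-butyl(dimethyl)silyl]oxy}-6-methylheptan-2-yl]-4-methoxy-5-methyl-5,6,7,8-tetrahydronaphthalene-1-carboxylate | CC(C)(C)[Si](C)(C)OC[C@H](C)CCC[C@H](C)[C@@H]1CC[C@@H](C)c2c(OC)ccc(C(=O)OC)c21 | intermediate
18 | disodium salt of (5R,8S)-8-[(2S,6R)-7-{[tert-butyl(dimethyl)silyl]oxy}-6-methylheptan-2-yl]-4-hydroxy-5-methyl-5,6,7,8-tetrahydronaphthalene-1-carboxylic acid | [Na+].[Na+].CC(C)(C)[Si](C)(C)OC[C@H](C)CCC[C@H](C)[C@@H]1CC[C@@H](C)c2c([O-])ccc(C(=O)[O-])c21 | intermediate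
19 | (5R,8S)-4-hydroxy-8-[(2S,6R)-7-hydroxy-6-methylheptan-2-yl]-5-methyl-5,6,7,8-tetrahydronaphthalene-1-carboxylic acid | OC[C@H](C)CCC[C@H](C)[C@@H]1CC[C@@H](C)c2c(O)ccc(C(=O)O)c21 | intermediate
20 | prop-2-en-1-yl (5R,8S)-8-[(2S,6R)-7-hydroxy-6-methylheptan-2-yl]-5-methyl-4-(prop-2-en-1-yloxy)-5,6,7,8-tetrahydronaphthalene-1-carboxylate | OC[C@H](C)CCC[C@H](C)[C@@H]1CC[C@@H](C)c2c(OCC=C)ccc(C(=O)OCC=C)c21 | intermediate
21 | 4-methylpent-3-enoic acid | CC(C)=CCC(=O)O | starting material
22 | prop-2-en-1-yl (5R,8S)-5-methyl-8-{(2S,6R)-6-methyl-7-[(4-methylpent-3-enoyl)oxy]heptan-2-yl}-4-(prop-2-en-1-yloxy)-5,6,7,8-tetrahydronaphthalene-1-carboxylate | CC(C)=CCC(=O)OC[C@H](C)CCC[C@H](C)[C@@H]1CC[C@@H](C)c2c(OCC=C)ccc(C(=O)OCC=C)c21 | intermediate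
23 | (5R,8S)-4-hydroxy-5-methyl-8-{(2S,6R)-6-methyl-7-[(4-methylpent-3-enoyl)oxy]heptan-2-yl}-5,6,7,8-tetrahydronaphthalene-1-carboxylic acid | CC(C)=CCC(=O)OC[C@H](C)CCC[C@H](C)[C@@H]1CC[C@@H](C)c2c(O)ccc(C(=O)O)c21 | target

**Step count and risks**

Total step count: 16. Longest linear sequence: 15 steps (steps 1–9 and 11–16, from 2-methoxystyrene); step 10 is a one-step side branch.

The three steps most likely to fail:

Step 9 (key step). Turnover may stall because the C8 ester next to the diene binds the cationic nickel centre. Ethylene may also be taken up at C2 (1,4-addition), or the product alkenes may isomerise. Fallback: build the C11 centre by copper-catalysed enantioselective allylic substitution. Setting out from compound 10, Stille coupling with (E)-3-(tributylstannyl)prop-2-en-1-ol (Pd(PPh3)4, LiCl, THF, 60 °C) should give methyl (5R)-8-[(1E)-3-hydroxyprop-1-en-1-yl]-4-methoxy-5-methyl-5,6-dihydronaphthalene-1-carboxylate F1. Appel bromination (CBr4, PPh3, CH2Cl2, 0 °C) should then give methyl (5R)-8-[(1E)-3-bromoprop-1-en-1-yl]-4-methoxy-5-methyl-5,6-dihydronaphthalene-1-carboxylate F2. SN2′ methylation with MeMgBr under CuBr·SMe2 and the chiral ferrocenyl diphosphine Taniaphos (CH2Cl2, −75 °C) places the methyl group on C11 and comes back to the route at compound 12.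

Step 12. Facial selectivity at C1 may be poor if the resident C4 and C11 centres oppose the catalyst, or hydrogen uptake may be slow at the crowded alkene beside the C8 ester. Fallback: let the C8 carboxyl group direct the metal. Setting out from compound 16, saponification (LiOH, THF/MeOH/H2O, 60 °C) should give (5R)-8-[(2S,6R)-7-{[tert-butyl(dimethyl)silyl]oxy}-6-methylheptan-2-yl]-4-methoxy-5-methyl-5,6-dihydronaphthalene-1-carboxylic acid F3. Carboxylate-directed asymmetric hydrogenation with a chiral spiro phosphino-oxazoline iridium complex ([Ir(cod)(SIPHOX)][B(3,5-(CF3)2C6H3)4], H2 (6 bar), Et3N, MeOH) should give (5R,8S)-8-[(2S,6R)-7-{[tert-butyl(dimethyl)silyl]oxy}-6-methylheptan-2-yl]-4-methoxy-5-methyl-5,6,7,8-tetrahydronaphthalene-1-carboxylic acid F4. The conditions of step 13 then cleave the aryl methyl ether and the silyl ether, and the route is rejoined at compound 19.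

Step 11. Oxidative addition of the β-branched alkyl bromide may be too slow, so that β-hydride elimination or protodeboronation of the alkylborane takes over. Fallback: form C13=C14 by olefination and saturate it later. Setting out from compound 12, hydroboration–oxidation (9-BBN, THF; then NaBO3·4H2O, H2O) should give methyl (5R)-8-[(2S)-4-hydroxybutan-2-yl]-4-methoxy-5-methyl-5,6-dihydronaphthalene-1-carboxylate F5, and Dess–Martin oxidation should give methyl (5R)-4-methoxy-5-methyl-8-[(2S)-4-oxobutan-2-yl]-5,6-dihydronaphthalene-1-carboxylate F6. From compound 14, substitution with 1-phenyl-1H-tetrazole-5-thiol (K2CO3, DMF) should give 5-{[(2S)-3-{[tert-butyl(dimethyl)silyl]oxy}-2-methylpropyl]sulfanyl}-1-phenyl-1H-tetrazole F7, and oxidation (H2O2, (NH4)6Mo7O24, EtOH) should give 5-{[(2S)-3-{[tert-butyl(dimethyl)silyl]oxy}-2-methylpropyl]sulfonyl}-1-phenyl-1H-tetrazole F8. Julia–Kocienski olefination of the aldehyde with this sulfone (KN(SiMe3)2, THF, −78 °C) should give methyl (5R)-8-[(2S,4E,6R)-7-{[tert-butyl(dimethyl)silyl]oxy}-6-methylhept-4-en-2-yl]-4-methoxy-5-methyl-5,6-dihydronaphthalene-1-carboxylate F9. The hydrogenation of step 12 then saturates both C13=C14 and C1=C2 and comes back to the route at compound 17.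

**Further compounds**

F1 | step 9 | methyl (5R)-8-[(1E)-3-hydroxyprop-1-en-1-yl]-4-methoxy-5-methyl-5,6-dihydronaphthalene-1-carboxylate | OC/C=C/C1=CC[C@@H](C)c2c(OC)ccc(C(=O)OC)c21
F2 | step 9 | methyl (5R)-8-[(1E)-3-bromoprop-1-en-1-yl]-4-methoxy-5-methyl-5,6-dihydronaphthalene-1-carboxylate | BrC/C=C/C1=CC[C@@H](C)c2c(OC)ccc(C(=O)OC)c21
F3 | step 12 | (5R)-8-[(2S,6R)-7-{[tert-butyl(dimethyl)silyl]oxy}-6-methylheptan-2-yl]-4-methoxy-5-methyl-5,6-dihydronaphthalene-1-carboxylic acid | CC(C)(C)[Si](C)(C)OC[C@H](C)CCC[C@H](C)C1=CC[C@@H](C)c2c(OC)ccc(C(=O)O)c21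
F4 | step 12 | (5R,8S)-8-[(2S,6R)-7-{[tert-butyl(dimethyl)silyl]oxy}-6-methylheptan-2-yl]-4-methoxy-5-methyl-5,6,7,8-tetrahydronaphthalene-1-carboxylic acid | CC(C)(C)[Si](C)(C)OC[C@H](C)CCC[C@H](C)[C@@H]1CC[C@@H](C)c2c(OC)ccc(C(=O)O)c21
F5 | step 11 | methyl (5R)-8-[(2S)-4-hydroxybutan-2-yl]-4-methoxy-5-methyl-5,6-dihydronaphthalene-1-carboxylate | OCC[C@H](C)C1=CC[C@@H](C)c2c(OC)ccc(C(=O)OC)c21
F6 | step 11 | methyl (5R)-4-methoxy-5-methyl-8-[(2S)-4-oxobutan-2-yl]-5,6-dihydronaphthalene-1-carboxylate | O=CC[C@H](C)C1=CC[C@@H](C)c2c(OC)ccc(C(=O)OC)c21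
F7 | step 11 | 5-{[(2S)-3-{[tert-butyl(dimethyl)silyl]oxy}-2-methylpropyl]sulfanyl}-1-phenyl-1H-tetrazole | CC(C)(C)[Si](C)(C)OC[C@H](C)CSc1nnnn1-c1ccccc1
F8 | step 11 | 5-{[(2S)-3-{[tert-butyl(dimethyl)silyl]oxy}-2-methylpropyl]sulfonyl}-1-phenyl-1H-tetrazole | CC(C)(C)[Si](C)(C)OC[C@H](C)CS(=O)(=O)c1nnnn1-c1ccccc1
F9 | step 11 | methyl (5R)-8-[(2S,4E,6R)-7-{[tert-butyl(dimethyl)silyl]oxy}-6-methylhept-4-en-2-yl]-4-methoxy-5-methyl-5,6-dihydronaphthalene-1-carboxylate | CC(C)(C)[Si](C)(C)OC[C@H](C)/C=C/C[C@H](C)C1=CC[C@@H](C)c2c(OC)ccc(C(=O)OC)c21
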